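**Retrosynthetic overview**

1. Feature: C4 of the tetralin is a diarylmethine carbon bonded to C1' of a naphthalene whose para carbon C4' carries OH, so C4 can come from the exocyclic carbon of a 1,4-naphthoquinone methide. Its ring neighbour C4a lies ortho to the C5–OMe carbon of the benzo ring.
2. Last stage: C1–OH from the C1 ketone by hydride delivery anti to the C4 aryl group (cis, 1S). Before that, the ketone is released from a dioxolane and C8–H comes from C8–Br.
3. Key disconnection C4–C4a: the saturated ring C1–C2–C3–C4–C4a–C8a is closed by a chiral-phosphoric-acid Friedel–Crafts cyclisation of a 4-bromoanisole ring onto the quinone methide released from a racemic 4-hydroxynaphthyl carbinol. Bromine para to OMe leaves only the ortho carbon free.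
4. The carbinol comes from C4–C1' bond formation between a lithiated O-silyl 4-bromo-8-methoxy-1-naphthol and a γ-ketal aldehyde. The aldehyde comes from 2-bromo-5-methoxybenzaldehyde and butenylmagnesium bromide (addition, oxidation, ketalisation, ozonolysis).
5. Ring order: both aromatic systems are purchased; the tetralin cyclohexane ring is the only ring formed (step 9).

Key step: step 9

Assumption: the catalyst antipode that delivers the (4S) series cannot be deduced on paper; the route is written for whichever TRIP enantiomer gives that series in a pilot run.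

**Route**

Step 1
Reactants: 1 2-bromo-5-methoxybenzaldehyde; 2 but-3-en-1-ylmagnesium bromide
Product: 3 rac-1-(2-bromo-5-methoxyphenyl)pent-4-en-1-ol
Conditions: 2 (1.2 equiv), THF, −78 → 0 °C; aq. NH4Cl
Reagents that add atoms: none
Why: Grignard 1,2-addition to the aldehyde is far faster at low temperature than magnesium–bromine exchange at the aryl bromide, and the configuration of the new carbinol does not matter because it is oxidised in step 2.

Step 2
Reactants: 3 rac-1-(2-bromo-5-methoxyphenyl)pent-4-en-1-ol
Product: 4 1-(2-bromo-5-methoxyphenyl)pent-4-en-1-one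
Conditions: Dess–Martin periodinane (1.2 equiv), NaHCO3, CH2Cl2, 0 °C → rt
Reagents that add atoms: none
Why: Dess–Martin oxidation of a secondary benzylic alcohol is neutral and should leave the terminal alkene, the aryl bromide and the anisole untouched.

Step 3
Reactants: 4 1-(2-bromo-5-methoxyphenyl)pent-4-en-1-one
Product: 5 2-(2-bromo-5-methoxyphenyl)-2-(but-3-en-1-yl)-1,3-dioxolane
Conditions: HOCH2CH2OH (5 equiv), TsOH·H2O (5 mol%), toluene, Dean–Stark, reflux
Reagents that add atoms: ethylene glycol, OCCO
Why: acid-catalysed ketalisation with azeotropic water removal is routine for ortho-bromoaryl alkyl ketones, and the dioxolane withstands the organolithium step while keeping C1 a non-stereogenic sp3 carbon that does not deactivate the arene.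

Step 4
Reactants: 5 2-(2-bromo-5-methoxyphenyl)-2-(but-3-en-1-yl)-1,3-dioxolane
Product: 7 3-[2-(2-bromo-5-methoxyphenyl)-1,3-dioxolan-2-yl]propanal, via secondary ozonide 6 (not isolated)
Conditions: O3, CH2Cl2, −78 °C (Sudan III end point); PPh3, −78 °C → rt
Reagents that add atoms: ozone, [O-][O+]=O
Why: ozonolysis with reductive work-up, in which the monosubstituted alkene is consumed well before the bromoanisole ring is attacked and the ketal carbon carries no oxidisable C–H bond.

Step 5
Reactants: 8 8-methoxynaphthalen-1-ol
Product: 9 4-bromo-8-methoxynaphthalen-1-ol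
Conditions: NBS (1.0 equiv), MeCN, −20 → 0 °C, dark
Reagents that add atoms: N-bromosuccinimide, O=C1CCC(=O)N1Br
Why: electrophilic aromatic bromination, where the hydroxyl is the strongest donor and, being hydrogen-bonded to the peri methoxy oxygen in polar MeCN, is expected to direct para to C4 and not to C2.

Step 6
Reactants: 9 4-bromo-8-methoxynaphthalen-1-ol
Product: 10 [(4-bromo-8-methoxynaphthalen-1-yl)oxy](tert-butyl)dimethylsilane
Conditions: TBSCl (1.3 equiv), imidazole (2.5 equiv), DMAP (cat.), DMF, rt
Reagents that add atoms: tert-butyldimethylsilyl chloride, CC(C)(C)[Si](C)(C)Cl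
Why: standard silylation removes the acidic naphthol proton before halogen–lithium exchange, and the aryl silyl ether can later be cleaved by fluoride without acid.

Step 7
Reactants: 10 [(4-bromo-8-methoxynaphthalen-1-yl)oxy](tert-butyl)dimethylsilane; 7 3-[2-(2-bromo-5-methoxyphenyl)-1,3-dioxolan-2-yl]propanal
Product: 12 rac-3-[2-(2-bromo-5-methoxyphenyl)-1,3-dioxolan-2-yl]-1-{4-[(tert-butyldimethylsilyl)oxy]-5-methoxynaphthalen-1-yl}propan-1-ol, via naphthyllithium 11 (not isolated)
Conditions: 10 (1.2 equiv), n-BuLi (1.1 equiv), THF, −78 °C; then 7 (1.0 equiv), −78 °C; aq. NH4Cl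
Reagents that add atoms: none
Why: bromine–lithium exchange on the electron-rich naphthyl bromide is fast at −78 °C, the aryllithium adds to the aldehyde much faster than it exchanges with the aryl bromide of 7 or touches the ketal, and the carbinol is deliberately formed racemic because this centre is planarised in step 9.

Step 8
Reactants: 12 rac-3-[2-(2-bromo-5-methoxyphenyl)-1,3-dioxolan-2-yl]-1-{4-[(tert-butyldimethylsilyl)oxy]-5-methoxynaphthalen-1-yl}propan-1-ol
Product: 13 rac-4-{3-[2-(2-bromo-5-methoxyphenyl)-1,3-dioxolan-2-yl]-1-hydroxypropyl}-8-methoxynaphthalen-1-ol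
Conditions: TBAF (1.1 equiv), AcOH (1.1 equiv), THF, 0 °C; product used without delay
Reagents that add atoms: none
Why: fluoride cleaves the aryl silyl ether selectively, and acetic acid buffering keeps the naphthoxide concentration low so that the benzylic hydroxyl is not expelled before the catalyst is present.

Step 9
Reactants: 13 rac-4-{3-[2-(2-bromo-5-methoxyphenyl)-1,3-dioxolan-2-yl]-1-hydroxypropyl}-8-methoxynaphthalen-1-ol
Product: 15 4-[(4'S)-8'-bromo-5'-methoxy-3',4'-dihydro-2'H-spiro[[1,3]dioxolane-2,1'-naphthalen]-4'-yl]-8-methoxynaphthalen-1-ol, via naphthoquinone methide 14 (not isolated)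
Conditions: TRIP (10 mol%; the antipode that delivers (4'S)-15), 4 Å MS, PhCF3 (0.01 M), 0 °C → rt
Reagents that add atoms: none
Why: Proposed new method: the phosphoric acid ionises the benzylic C–OH bond of 13 with help from the para naphthol oxygen, so both carbinol enantiomers converge on one planar species, the (E)-naphthoquinone methide 14 held as a hydrogen-bonded ion pair with the chiral phosphate; the tethered arene carbon ortho to OMe then adds to the exocyclic methide carbon and proton loss restores both aromatic systems, while any 4-alkenylnaphthol formed by tautomerisation of 14 should re-enter by reprotonation. The closest known reaction type is the chiral-phosphoric-acid 1,6-Friedel–Crafts addition of indoles, naphthols and polyalkoxybenzenes to p-quinone methides generated in situ from p-hydroxybenzylic alcohols, together with the racemic acid-mediated cyclialkylation of 1,4-diarylbutan-1-ols to 1-aryltetralins; an intramolecular enantioselective version with a monomethoxy arene and an alkyl-substituted naphthoquinone methide has not been shown. The ring C1–C2–C3–C4–C4a–C8a closes in a 6-exo-trig mode with respect to the methide C=C, forming C4–C4a, and is helped by the quaternary ketal carbon in the tether. C4, the only stereocentre of 15, is set by the chiral phosphate, which is bound at the quinone methide oxygen and whose 3,3'-aryl groups must screen one face of the remote methide carbon. The step needs ortho-over-para regioselectivity, secured by bromine on the carbon para to OMe (ipso attack there is reversible and unproductive), and survival of the ketal, secured by molecular sieves that take up the released water. High dilution is used to suppress intermolecular attack by the naphthol ring of a second molecule.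

Step 10
Reactants: 15 4-[(4'S)-8'-bromo-5'-methoxy-3',4'-dihydro-2'H-spiro[[1,3]dioxolane-2,1'-naphthalen]-4'-yl]-8-methoxynaphthalen-1-ol
Product: 16 4-[(4'S)-5'-methoxy-3',4'-dihydro-2'H-spiro[[1,3]dioxolane-2,1'-naphthalen]-4'-yl]-8-methoxynaphthalen-1-ol
Conditions: H2 (1 atm), 10% Pd/C, Et3N (2 equiv), EtOAc–MeOH, rt, air excluded
Reagents that add atoms: none
Why: palladium-catalysed hydrogenolysis of the aryl C–Br bond with the amine as HBr scavenger, run at the ketal stage so that no aryl ketone is exposed to hydrogenation and the diarylmethine C4–H bond is not touched.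

Step 11
Reactants: 16 4-[(4'S)-5'-methoxy-3',4'-dihydro-2'H-spiro[[1,3]dioxolane-2,1'-naphthalen]-4'-yl]-8-methoxynaphthalen-1-ol
Product: 17 (4S)-4-(4-hydroxy-5-methoxynaphthalen-1-yl)-5-methoxy-3,4-dihydronaphthalen-1(2H)-one
Conditions: 1 M aq. HCl, THF, rt
Reagents that add atoms: water, O
Why: acid-catalysed ketal hydrolysis under mild aqueous conditions, with C4 not α to the new carbonyl and therefore unable to epimerise by enolisation.

Step 12
Reactants: 17 (4S)-4-(4-hydroxy-5-methoxynaphthalen-1-yl)-5-methoxy-3,4-dihydronaphthalen-1(2H)-one
Product: 18 (1S,4S)-4-(4-hydroxy-5-methoxynaphthalen-1-yl)-5-methoxy-1,2,3,4-tetrahydronaphthalen-1-ol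
Conditions: L-Selectride (3 equiv), THF, −78 °C; aq. NH4Cl (non-oxidative work-up)
Reagents that add atoms: none
Why: substrate-controlled hydride reduction, in which peri strain with the C5 methoxy group forces the C4 naphthyl group pseudoaxial so the bulky hydride attacks C1 from the opposite face (also the pseudoaxial trajectory), placing OH cis to the aryl group and giving (1S).

**Compound list**

1 | 2-bromo-5-methoxybenzaldehyde | COc1ccc(Br)c(C=O)c1 | starting material
2 | but-3-en-1-ylmagnesium bromide | C=CCC[Mg]Br | starting material
3 | rac-1-(2-bromo-5-methoxyphenyl)pent-4-en-1-ol | COc1ccc(Br)c(c1)C(O)CCC=C | intermediate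
4 | 1-(2-bromo-5-methoxyphenyl)pent-4-en-1-one | COc1ccc(Br)c(c1)C(=O)CCC=C | intermediate
5 | 2-(2-bromo-5-methoxyphenyl)-2-(but-3-en-1-yl)-1,3-dioxolane | COc1ccc(Br)c(c1)C1(CCC=C)OCCO1 | intermediate
6 | 3-{2-[2-(2-bromo-5-methoxyphenyl)-1,3-dioxolan-2-yl]ethyl}-1,2,4-trioxolane (secondary ozonide, not isolated) | COc1ccc(Br)c(c1)C1(CCC2OCOO2)OCCO1 | intermediate
7 | 3-[2-(2-bromo-5-methoxyphenyl)-1,3-dioxolan-2-yl]propanal | COc1ccc(Br)c(c1)C1(CCC=O)OCCO1 | intermediate
8 | 8-methoxynaphthalen-1-ol | COc1cccc2cccc(O)c12 | starting material
9 | 4-bromo-8-methoxynaphthalen-1-ol | COc1cccc2c(Br)ccc(O)c12 | intermediate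
10 | [(4-bromo-8-methoxynaphthalen-1-yl)oxy](tert-butyl)dimethylsilane | COc1cccc2c(Br)ccc(O[Si](C)(C)C(C)(C)C)c12 | intermediate
11 | {4-[(tert-butyldimethylsilyl)oxy]-5-methoxynaphthalen-1-yl}lithium (not isolated) | COc1cccc2c([Li])ccc(O[Si](C)(C)C(C)(C)C)c12 | intermediate
12 | rac-3-[2-(2-bromo-5-methoxyphenyl)-1,3-dioxolan-2-yl]-1-{4-[(tert-butyldimethylsilyl)oxy]-5-methoxynaphthalen-1-yl}propan-1-ol | COc1ccc(Br)c(c1)C1(OCCO1)CCC(O)c1ccc(O[Si](C)(C)C(C)(C)C)c2c(OC)cccc12 | intermediate
13 | rac-4-{3-[2-(2-bromo-5-methoxyphenyl)-1,3-dioxolan-2-yl]-1-hydroxypropyl}-8-methoxynaphthalen-1-ol | COc1ccc(Br)c(c1)C1(OCCO1)CCC(O)c1ccc(O)c2c(OC)cccc12 | intermediate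
14 | (4E)-4-{3-[2-(2-bromo-5-methoxyphenyl)-1,3-dioxolan-2-yl]propylidene}-8-methoxynaphthalen-1(4H)-one (not isolated) | COc1ccc(Br)c(c1)C1(OCCO1)CC/C=C1\C=CC(=O)c2c(OC)cccc12 | intermediate
15 | 4-[(4'S)-8'-bromo-5'-methoxy-3',4'-dihydro-2'H-spiro[[1,3]dioxolane-2,1'-naphthalen]-4'-yl]-8-methoxynaphthalen-1-ol | COc1ccc(Br)c2c1[C@H](c1ccc(O)c3c(OC)cccc13)CCC21OCCO1 | intermediate
16 | 4-[(4'S)-5'-methoxy-3',4'-dihydro-2'H-spiro[[1,3]dioxolane-2,1'-naphthalen]-4'-yl]-8-methoxynaphthalen-1-ol | COc1cccc2c1[C@H](c1ccc(O)c3c(OC)cccc13)CCC21OCCO1 | intermediate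
17 | (4S)-4-(4-hydroxy-5-methoxynaphthalen-1-yl)-5-methoxy-3,4-dihydronaphthalen-1(2H)-one | COc1cccc2c1[C@H](c1ccc(O)c3c(OC)cccc13)CCC2=O | intermediate
18 | (1S,4S)-4-(4-hydroxy-5-methoxynaphthalen-1-yl)-5-methoxy-1,2,3,4-tetrahydronaphthalen-1-ol (cis) | COc1cccc2c1[C@H](c1ccc(O)c3c(OC)cccc13)CC[C@@H]2O | target

**Totals**

Total step count: 12. Longest linear sequence: 10 steps (steps 1–4 and 7–12, from 1); the naphthol branch (steps 5–6) joins at step 7.

**Steps most likely to fail**

Step 9 (Proposed new method). The attacking carbon is only singly activated (ortho to OMe, meta to Br, next to the ketal carbon), so ring closure may be outrun by intermolecular attack of the naphthol ring of another molecule or by diversion of the quinone methide into the alkenylnaphthol. Facial discrimination may also be weak, because the phosphate is anchored at the oxygen remote from the methide carbon and the nucleophile offers no second hydrogen-bond contact. A more acidic, more confined BINOL N-triflyl phosphoramide is the first adjustment within the step. The fallback gives up asymmetric induction and uses known chemistry. Setting out from 13, an achiral acid (diphenyl phosphate, CH2Cl2–HFIP, 4 Å MS), in a classical cyclialkylation of a benzylic alcohol onto a tethered anisole, should give racemic 4-[8'-bromo-5'-methoxy-3',4'-dihydro-2'H-spiro[[1,3]dioxolane-2,1'-naphthalen]-4'-yl]-8-methoxynaphthalen-1-ol F1. This is resolved by preparative chromatography on a polysaccharide chiral stationary phase, and the (4S) enantiomer rejoins the route at 15.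

Step 12. Hydride delivery may not discriminate the two faces of the C1 carbonyl well enough, so the trans C1 epimer would form beside the cis alcohol. The fallback replaces substrate control by catalyst control. Setting out from 17, a Noyori-type asymmetric transfer hydrogenation with RuCl[(S,S)-TsDPEN](p-cymene) in HCO2H–Et3N, the antipode that reduces 1-tetralones to (S)-1-tetralols, fixes (1S) independently of the ring conformation and in the matched sense. It returns directly to 18 without new intermediates.

Step 8. During desilylation the naphthoxide may expel the benzylic hydroxyl, and the resulting quinone methide would oligomerise; the electron-rich naphthol may also oxidise in air on handling. The fallback avoids the silyl group and steps 6–8 altogether. Setting out from 9, n-BuLi (2.1 equiv, THF, −78 °C) deprotonates the naphthol and then exchanges the bromide, as known for bromophenoxides, to give lithium 4-lithio-8-methoxynaphthalen-1-olate F2. This is added to aldehyde 7 at −78 °C and quenched cold with pH 7 buffer, coming back to the route at 13.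

**Further compounds**

F1 | step 9 | rac-4-[8'-bromo-5'-methoxy-3',4'-dihydro-2'H-spiro[[1,3]dioxolane-2,1'-naphthalen]-4'-yl]-8-methoxynaphthalen-1-ol | COc1ccc(Br)c2c1C(c1ccc(O)c3c(OC)cccc13)CCC21OCCO1
F0 | step 12 | none | none
F2 | step 8 | lithium 4-lithio-8-methoxynaphthalen-1-olate | [Li+].[O-]c1ccc([Li])c2cccc(OC)c12
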